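**Retrosynthetic overview** (Cα bears CO2H, Cβ bears CH2CHO, Cγ bears CHO; ring atoms O1, C2–C5)
1. The strategy rests on ring carbon C5 of the dihydrofuran (O1, C2–C5), which is quaternary (two methyl groups). An allenyl ketone closed through oxygen onto C5 therefore cannot aromatise and can be stopped at the exocyclic C2=Cγ enol ether by loss of the Cγ proton. This O1–C5 closure (step 13) forms the only ring.
2. Allenyl ketone 23 comes from aldehyde 19 and lithiated 3-methylbuta-1,2-diene, then oxidation. The acetal-protected formyl group on Cγ comes from silyl enol ether 18 and trimethyl orthoformate.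
3. Cα and Cβ are set together by a syn-selective organocatalytic Michael addition of aldehyde 12 to nitrodiene 8. Afterwards CH2NO2 becomes CO2tBu and CHO becomes C≡CH, then CH2CHO.
4. Nitrodiene 8 comes from vinyl bromide 4 (2,3-dibromopropene plus a Grignard reagent) and a nitroenamine.
5. One aqueous acid step removes all protecting groups and equilibrates the push–pull alkene to E.

Key step: step 13

Remark: the CH2CHO arm on Cβ is carried as a 1,3-dioxolane rather than a dimethyl acetal, so that it cannot exchange with the free aldehyde of the other arm, which would erase the stereocentre Cβ.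

**Route**

Step 1
Reactants: 1 2-(2-bromoethyl)-2-methyl-1,3-dioxolane; 2 2,3-dibromoprop-1-ene
Product: 4 2-(4-bromopent-4-en-1-yl)-2-methyl-1,3-dioxolane, via Grignard reagent 3 (not isolated)
Conditions: 1, Mg, THF, 25 °C; then 2, CuI (5 mol %), THF, −20 → 0 °C
Reagents that add atoms: none
Why: Copper-catalysed Grignard allylation, in which only the allylic bromide of 2 is displaced (direct and allylic-transposed attack give the same product) and the vinylic bromide stays.

Step 2
Reactants: 4 2-(4-bromopent-4-en-1-yl)-2-methyl-1,3-dioxolane; 5 (E)-N,N-dimethyl-2-nitroethen-1-amine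
Product: 8 2-methyl-2-[(5E)-4-methylidene-6-nitrohex-5-en-1-yl]-1,3-dioxolane, via alkenyl Grignard reagent 6 (not isolated), via magnesium nitronate adduct 7 (not isolated)
Conditions: 4, Mg, THF, 45 °C; then 5, THF, −30 → 0 °C; then AcOH, H2O, 0 °C
Reagents that add atoms: none
Why: Nitro-olefination by addition–elimination: the alkenylmagnesium adds to the amine-bearing carbon of the nitroenamine, and acid work-up expels dimethylamine to give the conjugated nitroalkene in its more stable E form.

Step 3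
Reactants: 9 2-(2-bromoethyl)-1,3-dioxolane
Product: 12 3-(1,3-dioxolan-2-yl)propanal, via Grignard reagent 10 (not isolated), via hemiaminal magnesium salt 11 (not isolated)
Conditions: 9, Mg, THF, 25 °C; then DMF, 0 °C; then AcOH, H2O, 0 °C
Reagents that add atoms: N,N-dimethylformamide, CN(C)C=O
Why: Bouveault formylation of a Grignard reagent, whose hemiaminal salt collapses to the aldehyde only on work-up, so no second addition occurs.

Step 4
Reactants: 8 nitrodiene; 12 3-(1,3-dioxolan-2-yl)propanal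
Product: 13 (2S,3R)-2-(1,3-dioxolan-2-ylmethyl)-4-methylidene-7-(2-methyl-1,3-dioxolan-2-yl)-3-(nitromethyl)heptanal
Conditions: (R)-α,α-diphenylprolinol trimethylsilyl ether (10 mol %), 4-nitrophenol (10 mol %), toluene, 0 °C; crude product used at once
Reagents that add atoms: none
Why: Enamine-catalysed Michael addition of an aldehyde to a nitroalkene: the E-enamine of 12, shielded on one face by the CPh2(OSiMe3) group of the (R)-catalyst, attacks the nitrodiene 1,4 to the nitro group through the acyclic synclinal transition state, which should set Cβ (S) and Cα (R) together as the syn pair.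

Step 5
Reactants: 13 nitro aldehyde
Product: 14 2-[(2S,3R)-2-ethynyl-4-methylidene-7-(2-methyl-1,3-dioxolan-2-yl)-3-(nitromethyl)heptyl]-1,3-dioxolane
Conditions: dimethyl (1-diazo-2-oxopropyl)phosphonate, K2CO3, MeOH, 0 °C → rt
Reagents that add atoms: dimethyl (1-diazo-2-oxopropyl)phosphonate, COP(=O)(OC)C(=[N+]=[N-])C(C)=O
Why: Seyferth–Gilbert homologation with the Ohira–Bestmann reagent turns the epimerisable aldehyde into a terminal alkyne that carries the one extra carbon needed and is inert in the next two steps.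

Step 6
Reactants: 14 nitro alkyne
Product: 15 (2R,3S)-3-(1,3-dioxolan-2-ylmethyl)-2-[5-(2-methyl-1,3-dioxolan-2-yl)pent-1-en-2-yl]pent-4-ynoic acid
Conditions: NaNO2 (3 equiv), AcOH (10 equiv), DMSO, 35 °C
Reagents that add atoms: sodium nitrite, [Na+].[O-]N=O; water, O
Why: Nef-type oxidation of a primary nitroalkane to the carboxylic acid (nitrosation to the nitrolic acid, nitrile oxide, hydrolysis) under weakly acidic conditions that should leave the dioxolanes and the configuration at Cα untouched.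

Step 7
Reactants: 15 acid
Product: 16 tert-butyl (2R,3S)-3-(1,3-dioxolan-2-ylmethyl)-2-[5-(2-methyl-1,3-dioxolan-2-yl)pent-1-en-2-yl]pent-4-ynoate
Conditions: O-tert-butyl-N,N′-diisopropylisourea, CH2Cl2, rt
Reagents that add atoms: O-tert-butyl-N,N′-diisopropylisourea, CC(C)NC(=NC(C)C)OC(C)(C)C
Why: Neutral isourea esterification (tert-butyl transfer to the carboxylate) gives an ester that later falls in the same acid step as the acetals.

Step 8
Reactants: 16 alkynyl ester
Product: 17 tert-butyl (2R,3S)-3-(1,3-dioxolan-2-ylmethyl)-2-[5-(2-methyl-1,3-dioxolan-2-yl)pent-1-en-2-yl]-5-oxopentanoate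
Conditions: [CpRu(MeCN)3]PF6 (5 mol %), 5,5′-bis(trifluoromethyl)-2,2′-bipyridine (5 mol %), NMP/H2O 4:1, 25 °C
Reagents that add atoms: water, O
Why: Ruthenium-catalysed anti-Markovnikov hydration of a terminal alkyne (via a vinylidene) should give the aldehyde under neutral conditions that touch neither the 1,1-disubstituted alkene nor the dioxolanes.

Step 9
Reactants: 17 ester aldehyde
Product: 18 trimethylsilyl enol ether of 17 (E/Z mixture; Cα and Cβ as in 17)
Conditions: TMSCl, Et3N, DMF, 60 °C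
Reagents that add atoms: chlorotrimethylsilane, C[Si](C)(C)Cl
Why: Amine-mediated enol silylation of the aldehyde; triethylamine does not enolise the tert-butyl ester, so only Cγ is activated.

Step 10
Reactants: 18 silyl enol ether
Product: 19 tert-butyl 4-(dimethoxymethyl)-3-(1,3-dioxolan-2-ylmethyl)-2-[5-(2-methyl-1,3-dioxolan-2-yl)pent-1-en-2-yl]-5-oxopentanoate (Cγ epimers; Cα and Cβ as in 17)
Conditions: HC(OMe)3 (3 equiv), TMSOTf (10 mol %), CH2Cl2, −78 °C; Et3N quench at −78 °C; used crude
Reagents that add atoms: trimethyl orthoformate, COC(OC)OC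
Why: Mukaiyama-type addition of the silyl enol ether to the dimethoxycarbenium ion puts the future formyl carbon on Cγ already as its acetal while the old aldehyde carbon stays free, so the two carbonyl carbons on Cγ are differentiated (the Cγ configuration is irrelevant, as Cγ ends sp2).

Step 11
Reactants: 19 aldehyde acetal; 20 3-methylbuta-1,2-diene
Product: 22 tert-butyl 4-(dimethoxymethyl)-3-(1,3-dioxolan-2-ylmethyl)-5-hydroxy-8-methyl-2-[5-(2-methyl-1,3-dioxolan-2-yl)pent-1-en-2-yl]nona-6,7-dienoate (diastereomer mixture at C4 and C5), via allenyllithium 21 (not isolated)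
Conditions: 20, n-BuLi, THF, −78 → −40 °C; then 19, −78 °C; aq. NH4Cl
Reagents that add atoms: none
Why: 1,2-Addition of a lithiated allene to an aldehyde: the reagent should react at its lithium-bearing carbon because the other terminus carries two methyl groups, so the allene is kept, and at −78 °C addition should outrun deprotonation next to the ester or the acetal.

Step 12
Reactants: 22 allenyl carbinol
Product: 23 tert-butyl 4-(dimethoxymethyl)-3-(1,3-dioxolan-2-ylmethyl)-8-methyl-2-[5-(2-methyl-1,3-dioxolan-2-yl)pent-1-en-2-yl]-5-oxonona-6,7-dienoate (either epimer at Cγ; Cα and Cβ as in 17)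
Conditions: Dess–Martin periodinane, pyridine, CH2Cl2, 0 °C
Reagents that add atoms: none
Why: Dess–Martin oxidation of an α-allenic alcohol to the allenyl ketone, buffered so that the β-keto acetal does not lose methanol.

Step 13
Reactants: 23 allenyl ketone
Product: 24 tert-butyl (2R,3S,4E)-5,5-dimethoxy-4-(5,5-dimethylfuran-2(5H)-ylidene)-3-(1,3-dioxolan-2-ylmethyl)-2-[5-(2-methyl-1,3-dioxolan-2-yl)pent-1-en-2-yl]pentanoate (may form as an E/Z mixture)
Conditions: Ph3PAuNTf2 (5 mol %), 2,6-di-tert-butylpyridine (1 equiv), 4 Å MS, CH2Cl2, 0 °C → rt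
Reagents that add atoms: none
Why: Proposed new method: Ph3PAuNTf2 (monovalent gold) activates the distal C=C of the allene and the ketone oxygen adds to the dimethyl-bearing terminus in a 5-endo-trig closure (O1–C5 bond, ring O1/C2–C5), giving a 4-aurated 5,5-dimethyl-2H-furan-1-ium ion; because C5 has no hydrogen the usual aromatising proton loss is closed, so the hindered pyridine should remove the proton on Cγ (α to the oxocarbenium carbon C2 and further acidified by the acetal) to give the exocyclic C2=Cγ enol ether, and protodeauration at C4 by the pyridinium ion turns the catalyst over. The closest known reactions are the gold- or silver-catalysed cycloisomerisation of allenyl ketones to furans and of α-hydroxyallenes to 2,5-dihydrofurans, the latter being the path the enol tautomer of 23 would take to the same product. No stereocentre is created: Cγ loses its stereogenicity, so both epimers of 23 converge, and the C2=Cγ geometry is left to thermodynamic equilibration in step 14. The step needs Cγ–H loss to outrun 1,2-methyl migration from C5 to C4 (which would give an aromatic furan), methanol loss and 4π-closure; the quaternary C5, the acidic Cγ–H with a non-coordinating base present, and keeping Cγ sp3 as the acetal are what should secure this.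

Step 14
Reactants: 24 ylidene dihydrofuran
Product: 25 (2R,3S,4E)-4-(5,5-dimethylfuran-2(5H)-ylidene)-5-oxo-3-(2-oxoethyl)-2-(6-oxohept-1-en-2-yl)pentanoic acid (CNP0150297.1)
Conditions: TFA/H2O/CH2Cl2 (4:1:4), 0 °C → rt
Reagents that add atoms: water, O
Why: Acid hydrolysis of the dimethyl acetal and both dioxolanes together with acidolysis of the tert-butyl ester; the unmasked formyl group makes C2=Cγ a push–pull alkene that can rotate through its protonated form and should settle as the E isomer, with the branched Cβ next to O1.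

**Compound list**

1 | 2-(2-bromoethyl)-2-methyl-1,3-dioxolane | CC1(CCBr)OCCO1 | starting material
2 | 2,3-dibromoprop-1-ene | C=C(Br)CBr | starting material
3 | [2-(2-methyl-1,3-dioxolan-2-yl)ethyl]magnesium bromide | CC1(CC[Mg]Br)OCCO1 | intermediate
4 | 2-(4-bromopent-4-en-1-yl)-2-methyl-1,3-dioxolane | C=C(Br)CCCC1(C)OCCO1 | intermediate
5 | (E)-N,N-dimethyl-2-nitroethen-1-amine | CN(C)/C=C/[N+](=O)[O-] | starting material
6 | [5-(2-methyl-1,3-dioxolan-2-yl)pent-1-en-2-yl]magnesium bromide | C=C([Mg]Br)CCCC1(C)OCCO1 | intermediate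
7 | bromomagnesium nitronate of N,N-dimethyl-2-methylidene-5-(2-methyl-1,3-dioxolan-2-yl)-1-(nitromethyl)pentan-1-amine | C=C(CCCC1(C)OCCO1)C(N(C)C)C=[N+]([O-])O[Mg]Br | intermediate
8 | 2-methyl-2-[(5E)-4-methylidene-6-nitrohex-5-en-1-yl]-1,3-dioxolane | C=C(CCCC1(C)OCCO1)/C=C/[N+](=O)[O-] | intermediate
9 | 2-(2-bromoethyl)-1,3-dioxolane | BrCCC1OCCO1 | starting material
10 | [2-(1,3-dioxolan-2-yl)ethyl]magnesium bromide | Br[Mg]CCC1OCCO1 | intermediate
11 | bromomagnesium 1-(dimethylamino)-3-(1,3-dioxolan-2-yl)propan-1-olate | CN(C)C(CCC1OCCO1)O[Mg]Br | intermediate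
12 | 3-(1,3-dioxolan-2-yl)propanal | O=CCCC1OCCO1 | intermediate
13 | (2S,3R)-2-(1,3-dioxolan-2-ylmethyl)-4-methylidene-7-(2-methyl-1,3-dioxolan-2-yl)-3-(nitromethyl)heptanal | C=C(CCCC1(C)OCCO1)[C@H](C[N+](=O)[O-])[C@H](CC2OCCO2)C=O | intermediate
14 | 2-[(2S,3R)-2-ethynyl-4-methylidene-7-(2-methyl-1,3-dioxolan-2-yl)-3-(nitromethyl)heptyl]-1,3-dioxolane | C=C(CCCC1(C)OCCO1)[C@H](C[N+](=O)[O-])[C@H](CC2OCCO2)C#C | intermediate
15 | (2R,3S)-3-(1,3-dioxolan-2-ylmethyl)-2-[5-(2-methyl-1,3-dioxolan-2-yl)pent-1-en-2-yl]pent-4-ynoic acid | C=C(CCCC1(C)OCCO1)[C@H](C(=O)O)[C@H](CC2OCCO2)C#C | intermediate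
16 | tert-butyl (2R,3S)-3-(1,3-dioxolan-2-ylmethyl)-2-[5-(2-methyl-1,3-dioxolan-2-yl)pent-1-en-2-yl]pent-4-ynoate | C=C(CCCC1(C)OCCO1)[C@H](C(=O)OC(C)(C)C)[C@H](CC2OCCO2)C#C | intermediate
17 | tert-butyl (2R,3S)-3-(1,3-dioxolan-2-ylmethyl)-2-[5-(2-methyl-1,3-dioxolan-2-yl)pent-1-en-2-yl]-5-oxopentanoate | C=C(CCCC1(C)OCCO1)[C@H](C(=O)OC(C)(C)C)[C@H](CC2OCCO2)CC=O | intermediate
18 | trimethylsilyl enol ether of 17 (5-(trimethylsilyloxy)pent-4-enoate, E/Z; Cα and Cβ as in 17) | C=C(CCCC1(C)OCCO1)[C@H](C(=O)OC(C)(C)C)[C@H](CC2OCCO2)C=CO[Si](C)(C)C | intermediate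
19 | tert-butyl 4-(dimethoxymethyl)-3-(1,3-dioxolan-2-ylmethyl)-2-[5-(2-methyl-1,3-dioxolan-2-yl)pent-1-en-2-yl]-5-oxopentanoate (C4 epimers; Cα and Cβ as in 17) | C=C(CCCC1(C)OCCO1)[C@H](C(=O)OC(C)(C)C)[C@H](CC2OCCO2)C(C=O)C(OC)OC | intermediate
20 | 3-methylbuta-1,2-diene | CC(C)=C=C | starting material
21 | (3-methylbuta-1,2-dien-1-yl)lithium | [Li]C=C=C(C)C | intermediate
22 | tert-butyl 4-(dimethoxymethyl)-3-(1,3-dioxolan-2-ylmethyl)-5-hydroxy-8-methyl-2-[5-(2-methyl-1,3-dioxolan-2-yl)pent-1-en-2-yl]nona-6,7-dienoate (C4/C5 mixture; Cα and Cβ as in 17) | C=C(CCCC1(C)OCCO1)[C@H](C(=O)OC(C)(C)C)[C@H](CC2OCCO2)C(C(OC)OC)C(O)C=C=C(C)C | intermediate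
23 | tert-butyl 4-(dimethoxymethyl)-3-(1,3-dioxolan-2-ylmethyl)-8-methyl-2-[5-(2-methyl-1,3-dioxolan-2-yl)pent-1-en-2-yl]-5-oxonona-6,7-dienoate (either C4 epimer; Cα and Cβ as in 17) | C=C(CCCC1(C)OCCO1)[C@H](C(=O)OC(C)(C)C)[C@H](CC2OCCO2)C(C(OC)OC)C(=O)C=C=C(C)C | intermediate
24 | tert-butyl (2R,3S,4E)-5,5-dimethoxy-4-(5,5-dimethylfuran-2(5H)-ylidene)-3-(1,3-dioxolan-2-ylmethyl)-2-[5-(2-methyl-1,3-dioxolan-2-yl)pent-1-en-2-yl]pentanoate | C=C(CCCC1(C)OCCO1)[C@H](C(=O)OC(C)(C)C)[C@H](CC2OCCO2)/C(C(OC)OC)=C3/C=CC(C)(C)O3 | intermediate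
25 | (2R,3S,4E)-4-(5,5-dimethylfuran-2(5H)-ylidene)-5-oxo-3-(2-oxoethyl)-2-(6-oxohept-1-en-2-yl)pentanoic acid | C=C(CCCC(C)=O)[C@H](C(=O)O)[C@H](CC=O)/C(C=O)=C1/C=CC(C)(C)O1 | target

**Step count and risks**

Total steps: 14. Longest linear sequence: 13 steps (1, 2, 4–14).

Steps most likely to fail:

1. Step 13 (new method). The furanium ion may instead undergo 1,2-methyl migration and aromatise, the β-keto acetal may lose methanol and then close in a 4π sense, or the allenyl ketone may oligomerise before the Cγ proton is removed. Fallback with known reactions, from 19 back to 24: 19 is treated with the dilithium salt of 2-methylbut-3-yn-2-ol F1 (from the alkynol and two equivalents of n-BuLi, THF, −78 °C) to give the propargylic diol F2. MnO2 in CH2Cl2 oxidises only the secondary propargylic alcohol, giving the γ-hydroxy ynone F3. Semi-hydrogenation over lead-poisoned Pd/CaCO3 with quinoline gives the Z-enone, which closes to the cyclic hemiketal F4. F4 can only dehydrate towards Cγ, because C3 is already sp2 and C5 is quaternary, so PPTS with 4 Å sieves in CH2Cl2 should give 24.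

2. Step 4. The enamine may add to the unsubstituted diene terminus (1,6) instead of 1,4, the nitrodiene may polymerise, and the aldehyde α-centre Cβ of the adduct may epimerise before step 5. Fallback, from 4 back to 17, on a lactone template: commercial 5,6-dihydro-2H-pyran-2-one (O=C1C=CCCO1) takes up (1,3-dioxolan-2-ylmethyl)magnesium bromide in a conjugate addition catalysed by CuBr·SMe2 and a chiral ferrocenyl diphosphine, giving (S)-4-(1,3-dioxolan-2-ylmethyl)oxan-2-one F5. LiN(SiMe3)2 and ZnCl2 convert F5 into its zinc enolate F6, which is coupled with 4 under Pd(dba)2/P(t-Bu)3 to the trans-3-alkenyl lactone F7, the alkenyl group entering anti to the C4 substituent. LiOH opens F7 to the hydroxy acid F8 (acidified cold and used at once). O-tert-butyl-N,N′-diisopropylisourea gives the hydroxy tert-butyl ester F9, and Dess–Martin oxidation gives 17.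

3. Step 11. The allenyllithium may react through its dimethyl-bearing carbon (propargylic transposition), or act as a base and cause methanol elimination from 19 or deprotonation next to the ester. Fallback, from 19 back to 23, building the allene by a ketene Wittig reaction: 19 is oxidised (NaClO2, NaH2PO4, 2-methylbut-2-ene) to the carboxylic acid F10 and activated with carbonyldiimidazole as the acyl imidazole F11. Methylenetriphenylphosphorane F12 (two equivalents, from Ph3PCH3Br and NaN(SiMe3)2) converts F11 into the acylphosphorane F13. F13 then olefinates dimethylketene F14, generated in the flask from isobutyryl chloride and Et3N, to give 23.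

**Further compounds**

F1 | step 13 | dilithium salt of 2-methylbut-3-yn-2-ol | [Li]C#CC(C)(C)O[Li]
F2 | step 13 | tert-butyl 4-(dimethoxymethyl)-3-(1,3-dioxolan-2-ylmethyl)-5,8-dihydroxy-8-methyl-2-[5-(2-methyl-1,3-dioxolan-2-yl)pent-1-en-2-yl]non-6-ynoate | C=C(CCCC1(C)OCCO1)[C@H](C(=O)OC(C)(C)C)[C@H](CC2OCCO2)C(C(OC)OC)C(O)C#CC(C)(C)O
F3 | step 13 | tert-butyl 4-(dimethoxymethyl)-3-(1,3-dioxolan-2-ylmethyl)-8-hydroxy-8-methyl-2-[5-(2-methyl-1,3-dioxolan-2-yl)pent-1-en-2-yl]-5-oxonon-6-ynoate | C=C(CCCC1(C)OCCO1)[C@H](C(=O)OC(C)(C)C)[C@H](CC2OCCO2)C(C(OC)OC)C(=O)C#CC(C)(C)O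
F4 | step 13 | cyclic hemiketal of the Z-enone: tert-butyl 5,5-dimethoxy-3-(1,3-dioxolan-2-ylmethyl)-4-(2-hydroxy-5,5-dimethyl-2,5-dihydrofuran-2-yl)-2-[5-(2-methyl-1,3-dioxolan-2-yl)pent-1-en-2-yl]pentanoate | C=C(CCCC1(C)OCCO1)[C@H](C(=O)OC(C)(C)C)[C@H](CC2OCCO2)C(C(OC)OC)C3(O)C=CC(C)(C)O3
F5 | step 4 | (S)-4-(1,3-dioxolan-2-ylmethyl)oxan-2-one | O=C1C[C@H](CC2OCCO2)CCO1
F6 | step 4 | chlorozinc enolate of F5 | Cl[Zn]OC1=C[C@H](CC2OCCO2)CCO1
F7 | step 4 | (3R,4S)-4-(1,3-dioxolan-2-ylmethyl)-3-[5-(2-methyl-1,3-dioxolan-2-yl)pent-1-en-2-yl]oxan-2-one | C=C(CCCC1(C)OCCO1)[C@@H]2C(=O)OCC[C@H]2CC3OCCO3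
F8 | step 4 | (2R,3S)-3-(1,3-dioxolan-2-ylmethyl)-5-hydroxy-2-[5-(2-methyl-1,3-dioxolan-2-yl)pent-1-en-2-yl]pentanoic acid | C=C(CCCC1(C)OCCO1)[C@H](C(=O)O)[C@H](CC2OCCO2)CCO
F9 | step 4 | tert-butyl (2R,3S)-3-(1,3-dioxolan-2-ylmethyl)-5-hydroxy-2-[5-(2-methyl-1,3-dioxolan-2-yl)pent-1-en-2-yl]pentanoate | C=C(CCCC1(C)OCCO1)[C@H](C(=O)OC(C)(C)C)[C@H](CC2OCCO2)CCO
F10 | step 11 | 5-tert-butoxy-2-(dimethoxymethyl)-3-(1,3-dioxolan-2-ylmethyl)-4-[5-(2-methyl-1,3-dioxolan-2-yl)pent-1-en-2-yl]-5-oxopentanoic acid | C=C(CCCC1(C)OCCO1)[C@H](C(=O)OC(C)(C)C)[C@H](CC2OCCO2)C(C(=O)O)C(OC)OC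
F11 | step 11 | acyl imidazole of F10 | C=C(CCCC1(C)OCCO1)[C@H](C(=O)OC(C)(C)C)[C@H](CC2OCCO2)C(C(=O)n3ccnc3)C(OC)OC
F12 | step 11 | methylenetriphenylphosphorane | C=P(c1ccccc1)(c1ccccc1)c1ccccc1
F13 | step 11 | tert-butyl 4-(dimethoxymethyl)-3-(1,3-dioxolan-2-ylmethyl)-2-[5-(2-methyl-1,3-dioxolan-2-yl)pent-1-en-2-yl]-5-oxo-6-(triphenyl-λ5-phosphanylidene)hexanoate | C=C(CCCC1(C)OCCO1)[C@H](C(=O)OC(C)(C)C)[C@H](CC2OCCO2)C(C(OC)OC)C(=O)C=P(c3ccccc3)(c3ccccc3)c3ccccc3
F14 | step 11 | dimethylketene | CC(C)=C=O
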